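**Plan**

- Retrosynthesis: the C7 carbonyl is taken back to a benzylic CH2; ring C is then cut at C8–C14 (6π closure of a dienylketene) and at C9–C11 (alkenyllithium plus cyclobutenedione); the ring B substituents are cut at C10–C1 (enolate allylation) and C5–C4 (conjugate isopropenylation).
- Enabling feature: ring C is a hexasubstituted hydroquinone with OH on C11 and C14 flanking OMe on C12 and isopropyl on C13. These four carbons map onto 3-isopropyl-4-methoxycyclobutenedione, and the C8=C9 alkene of a ring B cyclohexene supplies the other two.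
- Forward: ring B is bought as the six-membered enone 2-methylcyclohex-2-en-1-one, the isopropenyl group and the three-carbon chain are added in one flask, the ketone becomes an alkenyl iodide, and the squarate fragment is joined at C9–C11.
- Ring C is closed last by thermolysis (step 8). Protection, C7 oxidation, chain oxidation and deprotection follow.
- Stereochemistry: C5 comes from a ligand-controlled copper-catalysed conjugate addition; C10 comes from allylation of the resulting enolate anti to the isopropenyl group. Neither centre is enolisable afterwards.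

Key step: step 8

Assumption: abietane locants are used throughout (ring B = C5 to C10; ring C = C8, C9, C11 to C14; chain C1 to C3 on C10); the six ring carbons of 2-methylcyclohex-2-en-1-one become C9 (carbonyl carbon), C10, C5, C6, C7 and C8.
Assumption: the antipode of the chiral carbene ligand in step 2 is the one that gives the (3S) enolate; its sense of induction with an alkenyl Grignard reagent is to be confirmed on the first run.

Step 1
Reactants: 1 dimethyl squarate; 2 isopropylmagnesium chloride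
Product: 5 3-methoxy-4-(propan-2-yl)cyclobut-3-ene-1,2-dione, via chloromagnesium alkoxide 3 (not isolated), via trifluoroacetate 4 (not isolated)
Conditions: 2 (1.05 equiv), THF, −78 °C; (CF3CO)2O (1.2 equiv), −78 → 0 °C; aq NaHCO3
Reagents that add atoms: water, O
Why: 1,2-addition of the Grignard reagent to one squarate carbonyl, O-trifluoroacetylation and vinylogous ionisation with hydrolysis of the oxocarbenium ion (the standard squarate to alkylcyclobutenedione sequence) should replace one methoxy group by isopropyl, and no stereocentre remains.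

Step 2
Reactants: 6 2-methylcyclohex-2-en-1-one; 7 isopropenylmagnesium bromide; 8 allyl iodide
Product: 10 (2S,3S)-2-methyl-2-(prop-2-en-1-yl)-3-(prop-1-en-2-yl)cyclohexan-1-one, via magnesium enolate 9 (not isolated)
Conditions: Cu(OTf)2 (3 mol %), chiral hydroxyalkyl imidazolinium salt (precursor of an alkoxide-tethered N-heterocyclic carbene, 4 mol %), 7 (1.2 equiv), Et2O, −30 °C; then 8 (3 equiv), DMPU, −30 → 20 °C
Reagents that add atoms: none
Why: Copper-catalysed enantioselective conjugate addition of a Grignard reagent to an α-substituted cyclic enone, in which the catalyst formed from Cu(OTf)2 and the chiral carbene selects the enone face and sets C5 (3S in 9); the tetrasubstituted magnesium enolate is then C-allylated on the face anti to the pseudoaxial isopropenyl group, which should place the allyl chain trans and the methyl cis to isopropenyl at C10.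

Step 3
Reactants: 10 (2S,3S)-2-methyl-2-(prop-2-en-1-yl)-3-(prop-1-en-2-yl)cyclohexan-1-one
Product: 12 (2S,3S)-2-(3-hydroxypropyl)-2-methyl-3-(prop-1-en-2-yl)cyclohexan-1-one, via catechol boronate 11 (not isolated)
Conditions: catecholborane (1.2 equiv), RhCl(PPh3)3 (2 mol %), THF, 0 → 20 °C; then 3 M aq NaOH, 30 % H2O2, 0 °C
Reagents that add atoms: hydrogen peroxide, OO
Why: Rhodium-catalysed hydroboration with catecholborane is much faster for a monosubstituted terminal alkene than for the hindered 1,1-disubstituted isopropenyl group and, unlike the uncatalysed reaction, spares the ketone; alkaline peroxide then gives the anti-Markovnikov primary alcohol without touching either stereocentre.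

Step 4
Reactants: 12 (2S,3S)-2-(3-hydroxypropyl)-2-methyl-3-(prop-1-en-2-yl)cyclohexan-1-one
Product: 13 (2S,3S)-2-{3-[(tert-butyldimethylsilyl)oxy]propyl}-2-methyl-3-(prop-1-en-2-yl)cyclohexan-1-one
Conditions: TBSCl (1.2 equiv), imidazole (2.5 equiv), DMF, 20 °C
Reagents that add atoms: tert-butyldimethylsilyl chloride, CC(C)(C)[Si](C)(C)Cl
Why: Imidazole-mediated silylation of the primary alcohol is routine and also draws any cyclic hemiketal form of 12 back to the open keto ether.

Step 5
Reactants: 13 (2S,3S)-2-{3-[(tert-butyldimethylsilyl)oxy]propyl}-2-methyl-3-(prop-1-en-2-yl)cyclohexan-1-one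
Product: 14 (2S,3S)-2-{3-[(tert-butyldimethylsilyl)oxy]propyl}-2-methyl-3-(prop-1-en-2-yl)cyclohexan-1-one hydrazone (C=N geometry not controlled)
Conditions: N2H4·H2O (10 equiv), Et3N, EtOH, 80 °C, Ar
Reagents that add atoms: hydrazine, NN
Why: Hydrazone condensation of a ketone beside a quaternary carbon is slow but is driven by excess hydrazine at reflux, and the argon atmosphere prevents diimide formation that could reduce the isopropenyl group.

Step 6
Reactants: 14 (2S,3S)-2-{3-[(tert-butyldimethylsilyl)oxy]propyl}-2-methyl-3-(prop-1-en-2-yl)cyclohexan-1-one hydrazone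
Product: 16 tert-butyl{3-[(1S,6S)-2-iodo-1-methyl-6-(prop-1-en-2-yl)cyclohex-2-en-1-yl]propoxy}dimethylsilane, via diazoalkane 15 (not isolated)
Conditions: I2 (2.5 equiv), 1,1,3,3-tetramethylguanidine (6 equiv), THF, 0 → 20 °C
Reagents that add atoms: iodine, II
Why: Barton vinyl iodide synthesis, in which iodine oxidises the hydrazone to the diazoalkane, iodination with loss of N2 follows and base removes a proton; only C8 carries α-hydrogens, so a single alkenyl iodide regioisomer can form.

Step 7
Reactants: 16 tert-butyl{3-[(1S,6S)-2-iodo-1-methyl-6-(prop-1-en-2-yl)cyclohex-2-en-1-yl]propoxy}dimethylsilane; 5 3-methoxy-4-(propan-2-yl)cyclobut-3-ene-1,2-dione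
Product: 18 4-[(5S,6S)-6-{3-[(tert-butyldimethylsilyl)oxy]propyl}-6-methyl-5-(prop-1-en-2-yl)cyclohex-1-en-1-yl]-4-hydroxy-3-methoxy-2-(propan-2-yl)cyclobut-2-en-1-one (both carbinol epimers), via alkenyllithium 17 (not isolated)
Conditions: t-BuLi (2.05 equiv), THF, −78 °C; transfer into 5 (1.2 equiv), THF, −78 °C; sat. aq NH4Cl
Reagents that add atoms: none
Why: Iodine–lithium exchange gives the alkenyllithium without moving the double bond, and its 1,2-addition should occur at the more electrophilic carbonyl of 5, the one next to the methoxy-bearing carbon (the other is deactivated as a vinylogous ester); the new carbinol centre forms as a mixture that is erased in step 8.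

Step 8
Reactants: 18 4-[(5S,6S)-6-{3-[(tert-butyldimethylsilyl)oxy]propyl}-6-methyl-5-(prop-1-en-2-yl)cyclohex-1-en-1-yl]-4-hydroxy-3-methoxy-2-(propan-2-yl)cyclobut-2-en-1-one
Product: 21 (5S,6S)-5-{3-[(tert-butyldimethylsilyl)oxy]propyl}-3-methoxy-5-methyl-2-(propan-2-yl)-6-(prop-1-en-2-yl)-5,6,7,8-tetrahydronaphthalene-1,4-diol, via dienylketene 19 (not isolated), via cyclohexadienone 20 (not isolated)
Conditions: degassed toluene (0.02 M), 110 °C, Ar
Reagents that add atoms: none
Why: This is a Moore rearrangement, the thermal ring expansion of a 4-alkenyl-4-hydroxycyclobutenone. Conrotatory 4π opening breaks the C11–C14 bond of the four-membered ring with the donor hydroxyl rotating outward, so the ring B alkene lies cis to the ketene in 19. Ring C then closes by a thermally allowed disrotatory 6π electrocyclisation that forms C8–C14, and dienone 20 aromatises by transfer of the C8 hydrogen to oxygen. No stereocentre is created, C5 and C10 take no part, and the carbinol centre of 18 disappears on ring opening. The selectivity required is the placement of O, OMe, isopropyl and O on C11, C12, C13 and C14, which is fixed by the site of addition in step 7, and lactonisation of the ketene to a furanone should be disfavoured because the hydroxyl points away from it.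

Step 9
Reactants: 21 (5S,6S)-5-{3-[(tert-butyldimethylsilyl)oxy]propyl}-3-methoxy-5-methyl-2-(propan-2-yl)-6-(prop-1-en-2-yl)-5,6,7,8-tetrahydronaphthalene-1,4-diol
Product: 22 tert-butyl{3-[(1S,2S)-7-methoxy-5,8-bis(methoxymethoxy)-1-methyl-6-(propan-2-yl)-2-(prop-1-en-2-yl)-1,2,3,4-tetrahydronaphthalen-1-yl]propoxy}dimethylsilane
Conditions: NaH (3 equiv), MOMCl (3 equiv), DMF, 0 → 20 °C, Ar
Reagents that add atoms: chloromethyl methyl ether, COCCl
Why: Williamson-type alkylation of both phenoxides, in which the small electrophile should reach even the C11 oxygen beside the quaternary carbon, masks the air-sensitive hydroquinone for the oxidations that follow.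

Step 10
Reactants: 22 tert-butyl{3-[(1S,2S)-7-methoxy-5,8-bis(methoxymethoxy)-1-methyl-6-(propan-2-yl)-2-(prop-1-en-2-yl)-1,2,3,4-tetrahydronaphthalen-1-yl]propoxy}dimethylsilane
Product: 24 (3S,4S)-4-{3-[(tert-butyldimethylsilyl)oxy]propyl}-6-methoxy-5,8-bis(methoxymethoxy)-4-methyl-7-(propan-2-yl)-3-(prop-1-en-2-yl)-3,4-dihydronaphthalen-1(2H)-one, via benzylic alcohol 23 (not isolated)
Conditions: DDQ (2.5 equiv), 1,4-dioxane/H2O (9:1), 20 °C
Reagents that add atoms: water, O
Why: DDQ benzylic oxidation by hydride abstraction should select C7, which is para to the C12 methoxy group and ortho to the C14 acetal oxygen; water traps the cation and the benzylic alcohol is oxidised on to the aryl ketone, while the isolated isopropenyl group is not a substrate for DDQ.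

Step 11
Reactants: 24 (3S,4S)-4-{3-[(tert-butyldimethylsilyl)oxy]propyl}-6-methoxy-5,8-bis(methoxymethoxy)-4-methyl-7-(propan-2-yl)-3-(prop-1-en-2-yl)-3,4-dihydronaphthalen-1(2H)-one
Product: 25 (3S,4S)-4-(3-hydroxypropyl)-6-methoxy-5,8-bis(methoxymethoxy)-4-methyl-7-(propan-2-yl)-3-(prop-1-en-2-yl)-3,4-dihydronaphthalen-1(2H)-one
Conditions: TBAF (1.2 equiv), THF, 0 → 20 °C
Reagents that add atoms: none
Why: Fluoride cleavage of the primary silyl ether is selective, since aryl methoxymethyl ethers, the ketone and the alkene are inert to TBAF and C5 is not α to the carbonyl.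

Step 12
Reactants: 25 (3S,4S)-4-(3-hydroxypropyl)-6-methoxy-5,8-bis(methoxymethoxy)-4-methyl-7-(propan-2-yl)-3-(prop-1-en-2-yl)-3,4-dihydronaphthalen-1(2H)-one
Product: 27 3-[(1S,2S)-7-methoxy-5,8-bis(methoxymethoxy)-1-methyl-4-oxo-6-(propan-2-yl)-2-(prop-1-en-2-yl)-1,2,3,4-tetrahydronaphthalen-1-yl]propanoic acid, via aldehyde 26 (not isolated)
Conditions: TEMPO (20 mol %), PhI(OAc)2 (2.5 equiv), MeCN/H2O (1:1), 20 °C
Reagents that add atoms: water, O
Why: Oxoammonium (TEMPO) oxidation with PhI(OAc)2 as terminal oxidant in aqueous acetonitrile takes a primary alcohol through the aldehyde hydrate to the carboxylic acid and should leave the alkene and the acetals untouched.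

Step 13
Reactants: 27 3-[(1S,2S)-7-methoxy-5,8-bis(methoxymethoxy)-1-methyl-4-oxo-6-(propan-2-yl)-2-(prop-1-en-2-yl)-1,2,3,4-tetrahydronaphthalen-1-yl]propanoic acid
Product: 28 3-[(1S,2S)-5,8-dihydroxy-7-methoxy-1-methyl-4-oxo-6-(propan-2-yl)-2-(prop-1-en-2-yl)-1,2,3,4-tetrahydronaphthalen-1-yl]propanoic acid (CNP0249049.1)
Conditions: 3 M aq HCl/THF (1:2), 40 °C, Ar
Reagents that add atoms: none
Why: Acid hydrolysis of the two aryl methoxymethyl acetals, helped at C14 by the neighbouring carbonyl, should proceed in dilute aqueous acid, which without an alcohol cosolvent cannot esterify the acid and is too weak to hydrate the isopropenyl group.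

**Compound list**

1 | dimethyl squarate (3,4-dimethoxycyclobut-3-ene-1,2-dione) | COC1=C(OC)C(=O)C1=O | starting material
2 | isopropylmagnesium chloride | CC(C)[Mg]Cl | starting material
3 | chloromagnesium 2,3-dimethoxy-4-oxo-1-(propan-2-yl)cyclobut-2-en-1-olate (racemic) | COC1=C(OC)C(=O)C1(O[Mg]Cl)C(C)C | intermediate
4 | 2,3-dimethoxy-4-oxo-1-(propan-2-yl)cyclobut-2-en-1-yl trifluoroacetate (racemic) | COC1=C(OC)C(=O)C1(OC(=O)C(F)(F)F)C(C)C | intermediate
5 | 3-methoxy-4-(propan-2-yl)cyclobut-3-ene-1,2-dione | COC1=C(C(C)C)C(=O)C1=O | intermediate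
6 | 2-methylcyclohex-2-en-1-one | CC1=CCCCC1=O | starting material
7 | isopropenylmagnesium bromide | C=C(C)[Mg]Br | starting material
8 | allyl iodide | C=CCI | starting material
9 | bromomagnesium (3S)-2-methyl-3-(prop-1-en-2-yl)cyclohex-1-en-1-olate | C=C(C)[C@@H]1CCCC(O[Mg]Br)=C1C | intermediate
10 | (2S,3S)-2-methyl-2-(prop-2-en-1-yl)-3-(prop-1-en-2-yl)cyclohexan-1-one | C=C(C)[C@@H]1CCCC(=O)[C@@]1(C)CC=C | intermediate
11 | 2-{3-[(1S,2S)-1-methyl-6-oxo-2-(prop-1-en-2-yl)cyclohexyl]propyl}-1,3,2-benzodioxaborole | C=C(C)[C@@H]1CCCC(=O)[C@@]1(C)CCCB2Oc3ccccc3O2 | intermediate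
12 | (2S,3S)-2-(3-hydroxypropyl)-2-methyl-3-(prop-1-en-2-yl)cyclohexan-1-one | C=C(C)[C@@H]1CCCC(=O)[C@@]1(C)CCCO | intermediate
13 | (2S,3S)-2-{3-[(tert-butyldimethylsilyl)oxy]propyl}-2-methyl-3-(prop-1-en-2-yl)cyclohexan-1-one | C=C(C)[C@@H]1CCCC(=O)[C@@]1(C)CCCO[Si](C)(C)C(C)(C)C | intermediate
14 | (2S,3S)-2-{3-[(tert-butyldimethylsilyl)oxy]propyl}-2-methyl-3-(prop-1-en-2-yl)cyclohexan-1-one hydrazone | C=C(C)[C@@H]1CCCC(=NN)[C@@]1(C)CCCO[Si](C)(C)C(C)(C)C | intermediate
15 | tert-butyl{3-[(1S,2S)-6-diazo-1-methyl-2-(prop-1-en-2-yl)cyclohexyl]propoxy}dimethylsilane | C=C(C)[C@@H]1CCCC(=[N+]=[N-])[C@@]1(C)CCCO[Si](C)(C)C(C)(C)C | intermediate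
16 | tert-butyl{3-[(1S,6S)-2-iodo-1-methyl-6-(prop-1-en-2-yl)cyclohex-2-en-1-yl]propoxy}dimethylsilane | C=C(C)[C@@H]1CCC=C(I)[C@@]1(C)CCCO[Si](C)(C)C(C)(C)C | intermediate
17 | (5S,6S)-6-{3-[(tert-butyldimethylsilyl)oxy]propyl}-6-methyl-5-(prop-1-en-2-yl)cyclohex-1-en-1-yllithium | C=C(C)[C@@H]1CCC=C([Li])[C@@]1(C)CCCO[Si](C)(C)C(C)(C)C | intermediate
18 | 4-[(5S,6S)-6-{3-[(tert-butyldimethylsilyl)oxy]propyl}-6-methyl-5-(prop-1-en-2-yl)cyclohex-1-en-1-yl]-4-hydroxy-3-methoxy-2-(propan-2-yl)cyclobut-2-en-1-one (both carbinol epimers) | C=C(C)[C@@H]1CCC=C(C2(O)C(OC)=C(C(C)C)C2=O)[C@@]1(C)CCCO[Si](C)(C)C(C)(C)C | intermediate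
19 | (3Z)-4-[(5S,6S)-6-{3-[(tert-butyldimethylsilyl)oxy]propyl}-6-methyl-5-(prop-1-en-2-yl)cyclohex-1-en-1-yl]-4-hydroxy-3-methoxy-2-(propan-2-yl)buta-1,3-dien-1-one | C=C(C)[C@@H]1CCC=C(/C(O)=C(OC)\C(C(C)C)=C=O)[C@@]1(C)CCCO[Si](C)(C)C(C)(C)C | intermediate
20 | (5S,6S)-5-{3-[(tert-butyldimethylsilyl)oxy]propyl}-4-hydroxy-3-methoxy-5-methyl-2-(propan-2-yl)-6-(prop-1-en-2-yl)-6,7,8,8a-tetrahydronaphthalen-1(5H)-one (C8a unassigned) | C=C(C)[C@@H]1CCC2C(=O)C(C(C)C)=C(OC)C(O)=C2[C@@]1(C)CCCO[Si](C)(C)C(C)(C)C | intermediate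
21 | (5S,6S)-5-{3-[(tert-butyldimethylsilyl)oxy]propyl}-3-methoxy-5-methyl-2-(propan-2-yl)-6-(prop-1-en-2-yl)-5,6,7,8-tetrahydronaphthalene-1,4-diol | C=C(C)[C@@H]1CCc2c(O)c(C(C)C)c(OC)c(O)c2[C@@]1(C)CCCO[Si](C)(C)C(C)(C)C | intermediate
22 | tert-butyl{3-[(1S,2S)-7-methoxy-5,8-bis(methoxymethoxy)-1-methyl-6-(propan-2-yl)-2-(prop-1-en-2-yl)-1,2,3,4-tetrahydronaphthalen-1-yl]propoxy}dimethylsilane | C=C(C)[C@@H]1CCc2c(OCOC)c(C(C)C)c(OC)c(OCOC)c2[C@@]1(C)CCCO[Si](C)(C)C(C)(C)C | intermediate
23 | (3S,4S)-4-{3-[(tert-butyldimethylsilyl)oxy]propyl}-6-methoxy-5,8-bis(methoxymethoxy)-4-methyl-7-(propan-2-yl)-3-(prop-1-en-2-yl)-1,2,3,4-tetrahydronaphthalen-1-ol (both C1 epimers) | C=C(C)[C@@H]1CC(O)c2c(OCOC)c(C(C)C)c(OC)c(OCOC)c2[C@@]1(C)CCCO[Si](C)(C)C(C)(C)C | intermediate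
24 | (3S,4S)-4-{3-[(tert-butyldimethylsilyl)oxy]propyl}-6-methoxy-5,8-bis(methoxymethoxy)-4-methyl-7-(propan-2-yl)-3-(prop-1-en-2-yl)-3,4-dihydronaphthalen-1(2H)-one | C=C(C)[C@@H]1CC(=O)c2c(OCOC)c(C(C)C)c(OC)c(OCOC)c2[C@@]1(C)CCCO[Si](C)(C)C(C)(C)C | intermediate
25 | (3S,4S)-4-(3-hydroxypropyl)-6-methoxy-5,8-bis(methoxymethoxy)-4-methyl-7-(propan-2-yl)-3-(prop-1-en-2-yl)-3,4-dihydronaphthalen-1(2H)-one | C=C(C)[C@@H]1CC(=O)c2c(OCOC)c(C(C)C)c(OC)c(OCOC)c2[C@@]1(C)CCCO | intermediate
26 | 3-[(1S,2S)-7-methoxy-5,8-bis(methoxymethoxy)-1-methyl-4-oxo-6-(propan-2-yl)-2-(prop-1-en-2-yl)-1,2,3,4-tetrahydronaphthalen-1-yl]propanal | C=C(C)[C@@H]1CC(=O)c2c(OCOC)c(C(C)C)c(OC)c(OCOC)c2[C@@]1(C)CCC=O | intermediate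
27 | 3-[(1S,2S)-7-methoxy-5,8-bis(methoxymethoxy)-1-methyl-4-oxo-6-(propan-2-yl)-2-(prop-1-en-2-yl)-1,2,3,4-tetrahydronaphthalen-1-yl]propanoic acid | C=C(C)[C@@H]1CC(=O)c2c(OCOC)c(C(C)C)c(OC)c(OCOC)c2[C@@]1(C)CCC(=O)O | intermediate
28 | 3-[(1S,2S)-5,8-dihydroxy-7-methoxy-1-methyl-4-oxo-6-(propan-2-yl)-2-(prop-1-en-2-yl)-1,2,3,4-tetrahydronaphthalen-1-yl]propanoic acid | C=C(C)[C@@H]1CC(=O)c2c(O)c(C(C)C)c(OC)c(O)c2[C@@]1(C)CCC(=O)O | target

**Step count**

Total: 13 steps. Longest linear sequence: 12 steps (steps 2 to 13 from 2-methylcyclohex-2-en-1-one); step 1 prepares the second fragment.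

**Steps most likely to fail**

Step 2. An sp2 Grignard reagent may give poor facial selectivity with the chiral copper catalyst, and the enolate may be allylated with incomplete anti selectivity or more than once. The fallback sets out from 6, 7 and 8 and comes back at 10. The addition is run with achiral CuBr·SMe2 (5 mol %) in THF at −78 °C, followed by the same allylation, to give racemic trans-2-allyl-2-methyl-3-isopropenylcyclohexanone F1. The enantiomers are then separated by preparative supercritical-fluid chromatography on an amylose tris(3,5-dimethylphenylcarbamate) phase, and the (2S,3S) fraction is 10.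

Step 8. The ketene may be diverted through the free carbinol (inward rotation and lactonisation to a furanone), or the hydroquinone may be oxidised to the quinone during heating and isolation. The fallback sets out from 16 (with 5) and comes back at 22. After lithiation and addition as in step 7, the lithium alkoxide is trapped in the flask with chloromethyl methyl ether (DMPU, −78 → 0 °C) to give the O-methoxymethyl cyclobutenone adduct F2. Thermolysis in toluene at 110 °C, the same electrocyclic sequence with an alkoxy group that cannot lactonise, should give the hydroquinone mono(methoxymethyl) ether F3 (C11 OMOM, C14 OH). NaH and chloromethyl methyl ether in DMF then give 22.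

Step 10. The three ring oxygens are each flanked by two ortho groups and twisted out of conjugation, so hydride abstraction at C7 may be slow. DDQ may then attack the isopropyl methine or dealkylate the protected hydroquinone to the quinone. The fallback sets out from 22 and comes back at 24. Pyridinium tribromide in CH2Cl2/pyridine at 0 °C masks the isopropenyl group as the 1,2-dibromide of 22 F4 (the fully substituted arene has no position open to bromination). CrO3·3,5-dimethylpyrazole in CH2Cl2 at −20 °C, a classical chromium benzylic oxidation, gives the C7 keto dibromide F5. Zinc dust in AcOH/THF then restores the alkene and gives 24.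

**Further compounds**

F1 | step 2 | racemic trans-2-methyl-2-(prop-2-en-1-yl)-3-(prop-1-en-2-yl)cyclohexan-1-one (1:1 mixture of 10 and its enantiomer) | C=C(C)[C@@H]1CCCC(=O)[C@@]1(C)CC=C.C=C(C)[C@H]1CCCC(=O)[C@]1(C)CC=C
F2 | step 8 | 4-[(5S,6S)-6-{3-[(tert-butyldimethylsilyl)oxy]propyl}-6-methyl-5-(prop-1-en-2-yl)cyclohex-1-en-1-yl]-3-methoxy-4-(methoxymethoxy)-2-(propan-2-yl)cyclobut-2-en-1-one (both C4 epimers) | C=C(C)[C@@H]1CCC=C(C2(OCOC)C(OC)=C(C(C)C)C2=O)[C@@]1(C)CCCO[Si](C)(C)C(C)(C)C
F3 | step 8 | (5S,6S)-5-{3-[(tert-butyldimethylsilyl)oxy]propyl}-3-methoxy-4-(methoxymethoxy)-5-methyl-2-(propan-2-yl)-6-(prop-1-en-2-yl)-5,6,7,8-tetrahydronaphthalen-1-ol | C=C(C)[C@@H]1CCc2c(O)c(C(C)C)c(OC)c(OCOC)c2[C@@]1(C)CCCO[Si](C)(C)C(C)(C)C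
F4 | step 10 | dibromide of 22 with a 1,2-dibromopropan-2-yl group in place of isopropenyl (both epimers at the bromine-bearing carbon) | BrCC(C)(Br)[C@@H]1CCc2c(OCOC)c(C(C)C)c(OC)c(OCOC)c2[C@@]1(C)CCCO[Si](C)(C)C(C)(C)C
F5 | step 10 | C7 ketone of F4 (dibromide of 24) | BrCC(C)(Br)[C@@H]1CC(=O)c2c(OCOC)c(C(C)C)c(OC)c(OCOC)c2[C@@]1(C)CCCO[Si](C)(C)C(C)(C)C
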